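**Retrosynthetic overview**
1. Target 22 ⇐ dienyl triflate 21 (C9–OTf → C9–H) ⇐ 12-membered macrolactone 19 by a base-triggered ring contraction: the C9 acyl carbon moves from O13 to C8 (O→C acyl shift), forming the C8–C9 bond, the 10-membered carbocycle and the free CH2OH together.
2. 19 ⇐ ring-closing metathesis of bis-methacrylate 18; methacryloyl chloride supplies both the C6 ester and the C9–C10(–C14) unit.
3. 18 ⇐ Nozaki–Hiyama–Kishi (NHK) union at C6–C7 of bromobutenolide 3 (from tetronic acid and DMF) with aldehyde 13.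
4. 13 ⇐ (R)-2-vinyloxirane (C1–C3, sets C2), 2-methyl-1,3-dithiane (C4 and its methyl) and methyl acetate (C5–C6) through a chelation-controlled Mukaiyama aldol (sets C4).
5. Ring order: butenolide (bought in as tetronic acid) → 12-membered macrolactone → 10-membered carbocycle.

Assumption: enantiopure (R)-2-vinyloxirane is taken as a catalogue item (otherwise from hydrolytic kinetic resolution of the racemate); locants C1–C15 in the text are germacrane-type (C2 carries OAc, C4 the tertiary OH, C6 the methacrylate, C8 is the lactone enol carbon, C13 the CH2OH carbon).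

Step 1
Reactants: 1 tetronic acid (4-hydroxyfuran-2(5H)-one)
Product: 2 4-bromo-2-oxo-2,5-dihydrofuran-3-carbaldehyde
Conditions: DMF, PBr3, CHCl3, 0 → 60 °C; then H2O
Reagents that add atoms: N,N-dimethylformamide CN(C)C=O; phosphorus tribromide BrP(Br)Br; water O
Why: Vilsmeier–Haack–Arnold bromoformylation of the enolised 1,3-dicarbonyl formylates the nucleophilic C3 and exchanges the C4 enol OH for bromide, as in the standard 4-hydroxycoumarin case.

Step 2
Reactants: 2 4-bromo-2-oxo-2,5-dihydrofuran-3-carbaldehyde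
Product: 3 4-bromo-3-(hydroxymethyl)furan-2(5H)-one
Conditions: NaBH(OAc)3, THF, 0 °C
Reagents that add atoms: none
Why: the mild acyloxyborohydride reduces only the aldehyde (1,2-reduction) and leaves the lactone and the vinylogous acyl bromide untouched.

Step 3
Reactants: 4 2-methyl-1,3-dithiane; 5 (R)-2-vinyloxirane
Product: 8 2-[(2S)-2-(4-methoxybenzyloxy)but-3-en-1-yl]-2-methyl-1,3-dithiane, via 2-lithio-2-methyl-1,3-dithiane 6 (not isolated), via lithium alkoxide 7 (not isolated)
Conditions: n-BuLi, THF, −30 °C; 5, −78 → −20 °C; then PMBCl, Bu4NI, DMPU, 0 → 25 °C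
Reagents that add atoms: 4-methoxybenzyl chloride COc1ccc(CCl)cc1
Why: Corey–Seebach dithiane anion opens the vinyl epoxide by SN2 at the terminal CH2 in THF, so C2 keeps the configuration of 5 (no bond to it is broken), and the alkoxide is benzylated in the same pot (Williamson).

Step 4
Reactants: 8 2-[(2S)-2-(4-methoxybenzyloxy)but-3-en-1-yl]-2-methyl-1,3-dithiane
Product: 9 (4S)-4-(4-methoxybenzyloxy)hex-5-en-2-one
Conditions: MeI, CaCO3, MeCN/H2O (9:1), 45 °C
Reagents that add atoms: water O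
Why: alkylative dithiane hydrolysis under near-neutral conditions unmasks the methyl ketone without β-elimination of the PMB ether.

Step 5
Reactants: 9 (4S)-4-(4-methoxybenzyloxy)hex-5-en-2-one; 10 methyl acetate
Product: 12 methyl (3S,5S)-3-hydroxy-5-(4-methoxybenzyloxy)-3-methylhept-6-enoate, via 1-methoxy-1-(trimethylsilyloxy)ethene 11 (not isolated)
Conditions: 10, LiN(i-Pr)2, Me3SiCl, THF, −78 °C, then solvent switch; 9, TiCl4, CH2Cl2, −78 °C
Reagents that add atoms: none
Why: chelation-controlled Mukaiyama aldol in which TiCl4 bridges the ketone and the PMB ether oxygen in a six-membered chelate and the ketene acetal attacks anti to the vinyl group, giving the 2,4-anti tertiary carbinol needed at C4.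

Step 6
Reactants: 12 methyl (3S,5S)-3-hydroxy-5-(4-methoxybenzyloxy)-3-methylhept-6-enoate
Product: 13 (3S,5S)-3-hydroxy-5-(4-methoxybenzyloxy)-3-methylhept-6-enal
Conditions: i-Bu2AlH (2.2 equiv), CH2Cl2, −78 °C; aq. KNaC4H4O6 work-up
Reagents that add atoms: none
Why: partial ester reduction stops at the aldehyde because the β-aluminium alkoxide chelates and stabilises the tetrahedral intermediate at −78 °C.

Step 7
Reactants: 13 (3S,5S)-3-hydroxy-5-(4-methoxybenzyloxy)-3-methylhept-6-enal; 3 4-bromo-3-(hydroxymethyl)furan-2(5H)-one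
Product: 14 4-[(1R,3R,5S)-1,3-dihydroxy-5-(4-methoxybenzyloxy)-3-methylhept-6-en-1-yl]-3-(hydroxymethyl)furan-2(5H)-one
Conditions: CrCl2 (4 equiv), NiCl2 (5 mol%), (S)-N-[2-(4-isopropyl-4,5-dihydrooxazol-2-yl)-6-methylphenyl]methanesulfonamide, Et3N, THF, 25 °C
Reagents that add atoms: none
Why: Nozaki–Hiyama–Kishi coupling (zerovalent nickel inserts into the activated C–Br bond, transmetalation gives the alkenyl trivalent-chromium species, which adds to the aldehyde); the chiral sulfonamide ligand on chromium sets C6 (R) by reagent control because the quaternary C4 gives little 1,3-induction, and the antipodal ligand is used if the 6S alcohol dominates.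

Step 8
Reactants: 14 4-[(1R,3R,5S)-1,3-dihydroxy-5-(4-methoxybenzyloxy)-3-methylhept-6-en-1-yl]-3-(hydroxymethyl)furan-2(5H)-one; 15 methacryloyl chloride
Product: 16 {4-[(1R,3S,5S)-3-hydroxy-5-(4-methoxybenzyloxy)-3-methyl-1-(methacryloyloxy)hept-6-en-1-yl]-2-oxo-2,5-dihydrofuran-3-yl}methyl methacrylate
Conditions: 15 (2.5 equiv), Et3N, DMAP (cat.), CH2Cl2, −20 → 0 °C
Reagents that add atoms: none
Why: acylation of the primary C13 and secondary C6 hydroxyls, while the tertiary C4 hydroxyl does not react under these conditions.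

Step 9
Reactants: 16 the bis-methacrylate PMB ether
Product: 17 {4-[(1R,3S,5S)-3,5-dihydroxy-3-methyl-1-(methacryloyloxy)hept-6-en-1-yl]-2-oxo-2,5-dihydrofuran-3-yl}methyl methacrylate
Conditions: DDQ, CH2Cl2/pH 7 buffer, 0 °C
Reagents that add atoms: none
Why: oxidative cleavage of the electron-rich PMB ether; the electron-poor alkenes and esters are inert to DDQ.

Step 10
Reactants: 17 the C2 alcohol
Product: 18 {4-[(1R,3S,5S)-5-acetoxy-3-hydroxy-3-methyl-1-(methacryloyloxy)hept-6-en-1-yl]-2-oxo-2,5-dihydrofuran-3-yl}methyl methacrylate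
Conditions: Ac2O, pyridine, CH2Cl2, 25 °C
Reagents that add atoms: acetic anhydride CC(=O)OC(C)=O
Why: acetylation of the only secondary alcohol; the tertiary alcohol is not acylated without forcing conditions.

Step 11
Reactants: 18 the acetate bis-methacrylate
Product: 19 (5E,7S,9S,11R)-9-hydroxy-5,9-dimethyl-11-(methacryloyloxy)-4,15-dioxo-3,14-dioxabicyclo[10.3.0]pentadeca-1(12),5-dien-7-yl acetate
Conditions: second-generation Hoveyda–Grubbs catalyst [RuCl2(H2IMes)(=CH-C6H4-2-O-i-Pr)] (10 mol%), toluene (1 mM), 90 °C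
Reagents that add atoms: none
Why: ring-closing metathesis in which the catalyst loads on the monosubstituted C1 vinyl and closes onto the C13 methacrylate to give the 12-membered ring (closure onto the C6 methacrylate would need a 9-membered ring), with the E-enoate expected as the less strained isomer at this ring size.

Step 12
Reactants: 19 the 12-membered macrolactone
Product: 21 (4R,6S,8S,9E,11Z)-8-acetoxy-6-hydroxy-3-(hydroxymethyl)-6,10-dimethyl-2-oxo-11-(trifluoromethanesulfonyloxy)-2,4,5,6,7,8-hexahydrocyclodeca[b]furan-4-yl methacrylate, via lithium enolate 20 (not isolated)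
Conditions: LiN(SiMe3)2 (1.15 equiv), THF (2 mM), −78 → −20 °C; then PhNTf2, −78 → 0 °C
Reagents that add atoms: N-phenylbis(trifluoromethanesulfonimide) O=S(=O)(N(c1ccccc1)S(=O)(=O)C(F)(F)F)C(F)(F)F
Why: Proposed new method: γ-deprotonation of the butenolide gives a 2-oxidofuran whose C8 attacks the macrolactone carbonyl C9 through a six-membered transition state (C8–C9–O13–C13–C11=C7), the tetrahedral intermediate expels the O13 alkoxide, and proton transfer gives the strongly stabilised vinylogous β-keto-lactone enolate 20 as the thermodynamic sink, so the 12-membered lactone contracts to the 10-membered carbocycle and C13–OH is released; the enolate is then triflated on the ketone-derived oxygen with the ring enforcing C10 cis to C7; the closest known reactions are the Baker–Venkataraman O→C acyl transfer and Dieckmann-type ring contractions of macrolactones.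

Step 13
Reactants: 21 the dienyl triflate
Product: 22 (4R,6S,8S,9E,11E)-8-acetoxy-6-hydroxy-3-(hydroxymethyl)-6,10-dimethyl-2-oxo-2,4,5,6,7,8-hexahydrocyclodeca[b]furan-4-yl methacrylate (CNP0246543.2)
Conditions: Pd(PPh3)4 (5 mol%), LiCl, Bu3SnH, THF, 25 °C
Reagents that add atoms: none
Why: zerovalent palladium inserts into the enol triflate C–O bond, tin hydride transfers hydride and reductive elimination gives the C9–H alkene with retention of geometry, faster than ionisation of the hindered allylic acetate.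

**Compound list**
1 | tetronic acid (4-hydroxyfuran-2(5H)-one) | OC1=CC(=O)OC1 | starting material
2 | 4-bromo-2-oxo-2,5-dihydrofuran-3-carbaldehyde | O=CC1=C(Br)COC1=O | intermediate
3 | 4-bromo-3-(hydroxymethyl)furan-2(5H)-one | OCC1=C(Br)COC1=O | intermediate
4 | 2-methyl-1,3-dithiane | CC1SCCCS1 | starting material
5 | (R)-2-vinyloxirane | C=C[C@@H]1CO1 | starting material
6 | 2-lithio-2-methyl-1,3-dithiane | [Li]C1(C)SCCCS1 | intermediate
7 | lithium (2S)-1-(2-methyl-1,3-dithian-2-yl)but-3-en-2-olate | [Li+].C=C[C@@H]([O-])CC1(C)SCCCS1 | intermediate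
8 | 2-[(2S)-2-(4-methoxybenzyloxy)but-3-en-1-yl]-2-methyl-1,3-dithiane | C=C[C@@H](OCc1ccc(OC)cc1)CC2(C)SCCCS2 | intermediate
9 | (4S)-4-(4-methoxybenzyloxy)hex-5-en-2-one | CC(=O)C[C@H](OCc1ccc(OC)cc1)C=C | intermediate
10 | methyl acetate | COC(C)=O | starting material
11 | 1-methoxy-1-(trimethylsilyloxy)ethene | C=C(OC)O[Si](C)(C)C | intermediate
12 | methyl (3S,5S)-3-hydroxy-5-(4-methoxybenzyloxy)-3-methylhept-6-enoate | COC(=O)C[C@@](C)(O)C[C@H](OCc1ccc(OC)cc1)C=C | intermediate
13 | (3S,5S)-3-hydroxy-5-(4-methoxybenzyloxy)-3-methylhept-6-enal | O=CC[C@@](C)(O)C[C@H](OCc1ccc(OC)cc1)C=C | intermediate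
14 | 4-[(1R,3R,5S)-1,3-dihydroxy-5-(4-methoxybenzyloxy)-3-methylhept-6-en-1-yl]-3-(hydroxymethyl)furan-2(5H)-one | O[C@H](C[C@@](C)(O)C[C@H](OCc1ccc(OC)cc1)C=C)C1=C(CO)C(=O)OC1 | intermediate
15 | methacryloyl chloride | C=C(C)C(Cl)=O | starting material
16 | {4-[(1R,3S,5S)-3-hydroxy-5-(4-methoxybenzyloxy)-3-methyl-1-(methacryloyloxy)hept-6-en-1-yl]-2-oxo-2,5-dihydrofuran-3-yl}methyl methacrylate | C=C(C)C(=O)O[C@H](C[C@@](C)(O)C[C@H](OCc1ccc(OC)cc1)C=C)C1=C(COC(=O)C(C)=C)C(=O)OC1 | intermediate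
17 | {4-[(1R,3S,5S)-3,5-dihydroxy-3-methyl-1-(methacryloyloxy)hept-6-en-1-yl]-2-oxo-2,5-dihydrofuran-3-yl}methyl methacrylate | C=C(C)C(=O)O[C@H](C[C@@](C)(O)C[C@H](O)C=C)C1=C(COC(=O)C(C)=C)C(=O)OC1 | intermediate
18 | {4-[(1R,3S,5S)-5-acetoxy-3-hydroxy-3-methyl-1-(methacryloyloxy)hept-6-en-1-yl]-2-oxo-2,5-dihydrofuran-3-yl}methyl methacrylate | C=C(C)C(=O)O[C@H](C[C@@](C)(O)C[C@H](OC(C)=O)C=C)C1=C(COC(=O)C(C)=C)C(=O)OC1 | intermediate
19 | (5E,7S,9S,11R)-9-hydroxy-5,9-dimethyl-11-(methacryloyloxy)-4,15-dioxo-3,14-dioxabicyclo[10.3.0]pentadeca-1(12),5-dien-7-yl acetate | C=C(C)C(=O)O[C@@H]1C[C@@](C)(O)C[C@H](OC(C)=O)/C=C(C)/C(=O)OCC2=C1COC2=O | intermediate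
20 | lithium (4R,6S,8S,9E,11Z)-8-acetoxy-6-hydroxy-3-(hydroxymethyl)-6,10-dimethyl-4-(methacryloyloxy)-2-oxo-2,4,5,6,7,8-hexahydrocyclodeca[b]furan-11-olate | [Li+].C=C(C)C(=O)O[C@@H]1C[C@@](C)(O)C[C@H](OC(C)=O)/C=C(C)/C([O-])=C2/OC(=O)C(CO)=C21 | intermediate
21 | (4R,6S,8S,9E,11Z)-8-acetoxy-6-hydroxy-3-(hydroxymethyl)-6,10-dimethyl-2-oxo-11-(trifluoromethanesulfonyloxy)-2,4,5,6,7,8-hexahydrocyclodeca[b]furan-4-yl methacrylate | C=C(C)C(=O)O[C@@H]1C[C@@](C)(O)C[C@H](OC(C)=O)/C=C(C)/C(OS(=O)(=O)C(F)(F)F)=C2/OC(=O)C(CO)=C21 | intermediate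
22 | (4R,6S,8S,9E,11E)-8-acetoxy-6-hydroxy-3-(hydroxymethyl)-6,10-dimethyl-2-oxo-2,4,5,6,7,8-hexahydrocyclodeca[b]furan-4-yl methacrylate | C=C(C)C(=O)O[C@@H]1C[C@@](C)(O)C[C@H](OC(C)=O)/C=C(C)/C=C2/OC(=O)C(CO)=C21 | target

**Step count**
Total steps: 13. Longest linear sequence: 11 (steps 3 to 13, from 4 and 5).

**Three steps most likely to fail**

Step 12 (the proposed ring contraction). The 2-oxidofuran could instead expel the C13 carboxylate by β-elimination, accept the methacryloyl group from O6 through a more strained five-membered transition state, or be triflated on the lactone oxygen. The fallback uses known chemistry, sets out from 14 and comes back at 22. TBSCl and imidazole silylate only the primary alcohol to give the 13-O-TBS ether of 14 F1. Methacryloyl chloride 15, Et3N and DMAP give the 6-O-methacrylate F2. DDQ gives the C2 alcohol F3, and Ac2O in pyridine gives the C2 acetate F4. Cross-metathesis with methacrolein (second-generation Hoveyda–Grubbs catalyst) gives the (E)-enal F5. A vinylogous Mukaiyama aldol–elimination at high dilution (TBSOTf, i-Pr2NEt, then DBU) closes the ten-membered ring directly with the ylidene in place, giving the 4,13-bis-O-TBS ether of the target F6. HF·pyridine then gives 22.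

Step 11 (macrocyclic metathesis to a trisubstituted enoate). The closure may be slow or give the Z-enoate. The fallback sets out from 13 and 3 and comes back at 19. Acylation of 3 with 15 gives (4-bromo-2-oxo-2,5-dihydrofuran-3-yl)methyl methacrylate F7. Cross-metathesis of 13 with F7, which is reliably E-selective for methacrylates, gives the seco bromo aldehyde F8. A macrocyclic NHK reaction (CrCl2, NiCl2 cat., chiral sulfonamide ligand, THF, 2 mM) closes the 12-membered ring at C6–C7 to give the macrolactone alcohol F9. Methacrylation gives the 6-O-methacrylate F10, DDQ gives the C2 alcohol F11, and Ac2O in pyridine gives 19.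

Step 7 (configuration at C6). Ligand control may be weak on this β-hydroxy aldehyde. The fallback sets out from 3 and 13 and comes back at 14; it replaces stereoselective C–C bond formation by reagent-controlled ketone reduction. TBDPSCl and imidazole convert 3 into the silyl ether F12. An achiral NHK coupling with 13 (CrCl2, NiCl2 cat., DMSO) gives the C6-epimeric adduct F13. Dess–Martin periodinane oxidises both epimers to the single C6 ketone F14. Corey–Bakshi–Shibata reduction ((S)-2-methyl-CBS-oxazaborolidine, BH3·SMe2), with the butenolide as the large group, gives the (6R)-alcohol F15. Bu4NF buffered with AcOH removes the silyl group to give 14.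

**Further compounds**
F1 | step 12 | 13-O-TBS ether of 14 | O[C@H](C[C@@](C)(O)C[C@H](OCc1ccc(OC)cc1)C=C)C1=C(CO[Si](C)(C)C(C)(C)C)C(=O)OC1
F2 | step 12 | 6-O-methacrylate of F1 | C=C(C)C(=O)O[C@H](C[C@@](C)(O)C[C@H](OCc1ccc(OC)cc1)C=C)C1=C(CO[Si](C)(C)C(C)(C)C)C(=O)OC1
F3 | step 12 | C2 alcohol from F2 (PMB removed) | C=C(C)C(=O)O[C@H](C[C@@](C)(O)C[C@H](O)C=C)C1=C(CO[Si](C)(C)C(C)(C)C)C(=O)OC1
F4 | step 12 | C2 acetate of F3 | C=C(C)C(=O)O[C@H](C[C@@](C)(O)C[C@H](OC(C)=O)C=C)C1=C(CO[Si](C)(C)C(C)(C)C)C(=O)OC1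
F5 | step 12 | (E)-enal from F4 and methacrolein | C=C(C)C(=O)O[C@H](C[C@@](C)(O)C[C@H](OC(C)=O)/C=C(C)/C=O)C1=C(CO[Si](C)(C)C(C)(C)C)C(=O)OC1
F6 | step 12 | 4,13-bis-O-TBS ether of 22 | C=C(C)C(=O)O[C@@H]1C[C@@](C)(O[Si](C)(C)C(C)(C)C)C[C@H](OC(C)=O)/C=C(C)/C=C2/OC(=O)C(CO[Si](C)(C)C(C)(C)C)=C21
F7 | step 11 | (4-bromo-2-oxo-2,5-dihydrofuran-3-yl)methyl methacrylate | C=C(C)C(=O)OCC1=C(Br)COC1=O
F8 | step 11 | seco bromo aldehyde with (E)-enoate link | O=CC[C@@](C)(O)C[C@H](OCc1ccc(OC)cc1)/C=C(C)/C(=O)OCC1=C(Br)COC1=O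
F9 | step 11 | 12-membered macrolactone with free C6 hydroxyl and C2 PMB ether | O[C@@H]1C[C@@](C)(O)C[C@H](OCc2ccc(OC)cc2)/C=C(C)/C(=O)OCC3=C1COC3=O
F10 | step 11 | 6-O-methacrylate of F9 | C=C(C)C(=O)O[C@@H]1C[C@@](C)(O)C[C@H](OCc2ccc(OC)cc2)/C=C(C)/C(=O)OCC3=C1COC3=O
F11 | step 11 | C2 alcohol from F10 (PMB removed) | C=C(C)C(=O)O[C@@H]1C[C@@](C)(O)C[C@H](O)/C=C(C)/C(=O)OCC3=C1COC3=O
F12 | step 7 | 4-bromo-3-[(tert-butyldiphenylsilyloxy)methyl]furan-2(5H)-one | CC(C)(C)[Si](OCC1=C(Br)COC1=O)(c1ccccc1)c1ccccc1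
F13 | step 7 | 13-O-TBDPS NHK adduct as a mixture of C6 epimers | OC(C[C@@](C)(O)C[C@H](OCc1ccc(OC)cc1)C=C)C1=C(CO[Si](c2ccccc2)(c2ccccc2)C(C)(C)C)C(=O)OC1
F14 | step 7 | C6 ketone from F13 | O=C(C[C@@](C)(O)C[C@H](OCc1ccc(OC)cc1)C=C)C1=C(CO[Si](c2ccccc2)(c2ccccc2)C(C)(C)C)C(=O)OC1
F15 | step 7 | 13-O-TBDPS ether of 14 (6R alcohol) | O[C@H](C[C@@](C)(O)C[C@H](OCc1ccc(OC)cc1)C=C)C1=C(CO[Si](c2ccccc2)(c2ccccc2)C(C)(C)C)C(=O)OC1
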